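Slowness is what your product peak shows: in the grey run it takes 12.0 d to reach 57%, with 0.2 mol% of free catalyst in the flask.

| flask | substrate | partner | free catalyst | remark | time |
|---|---|---|---|---|---|
| grey | 20 mM | 1.1 equiv | 0.2 mol% | run made earlier |  |
| amber | 20 mM | 0.55 equiv | 0.2 mol% | run made earlier |  |
| red | 20 mM | 0.83 equiv | 0.2 mol% | run made earlier |  |
| green | 20 mM | 1.1 equiv | 0.1 mol% | run made earlier |  |
| noon | 20 mM | 1.10 equiv | 0.2 mol% | everything together in a closed stirred flask, run for 20 d | 20 d |
| autumn | 20 mM | 1.10 equiv (fed, over 20.0 d) | 0.2 mol% | a stirred flask in which partner is dosed at a steady rate over 20.0 d without added volume, worked up at 20 d | 20 d |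
| dusk | 20 mM (fed, over 20.0 d) | 1.10 equiv | 0.2 mol% | a stirred flask in which substrate is dosed at a steady rate over 20.0 d without added volume, worked up at 20 d | 20 d |
| winter | 20 mM | 1.10 equiv | 0.2 mol% | a single well-mixed tank run continuously and read at steady state, 20 d in it on average |  |

- grey (time / d: product / %): 1.04: 10; 2.00: 12; 5.00: 24; 12.0: 57
- amber (time / d: product / %): 1.25: 5; 3.00: 12; 6.00: 27; 15.0: 47
- red (time / d: product / %): 1.25: 6; 3.00: 16; 6.00: 31; 15.0: 64
- green (time / d: product / %): 1.25: 0; 3.00: 10; 6.00: 14; 15.0: 40

(readings scatter by 1.5 percentage points)

- the stated concentrations are those of everything mixed, before any reaction; amounts are the same in each set-up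
- the numbers in the tables scatter by 1.5 percentage points (one standard deviation)
- the feed brings no volume worth counting
- the earlier runs were made in a closed, stirred flask

1. the set-up with the highest amount of product at the outlet or at the end, in percent of the substrate put in ("none" if the first two lie within 2 percentage points) (noon / autumn / dusk / winter / none)
2. amount of product at the outlet or at the end, in percent of the substrate put in, noon
3. amount of product at the outlet or at the end, in percent of the substrate put in, autumn
4. amount of product at the outlet or at the end, in percent of the substrate put in, dusk
5. amount of product at the outlet or at the end, in percent of the substrate put in, winter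

Read the last row of each run against its catalyst. Grey reads 23.8 d⁻¹: this is the mean turnover frequency up to the last reading, product made per catalyst charged per day. Green, on half the catalyst, reads 26.7 d⁻¹ at its last reading, after 15.0 d, so in these two runs the product per day goes roughly with the loading. Red, with less partner, reads 21.3 d⁻¹, and amber, with less again, reads 15.7 d⁻¹, lower than grey.

Turnover frequency times loading times time is a budget: 95.0% for noon. I treat the large part as this budget and compute only the shortfall. Noon has grey's recipe, and grey after 12.0 d holds 10.6 mM of partner by difference, nearly what red holds after 6.00 d, 10.4 mM. From there red gains 0.0367 d⁻¹ of the charge, against 0.0475 d⁻¹ for grey up to its last reading. Over the remaining 8.00 d that gap costs 8.7 percentage points, so I reckon noon at 86.3%. I take this as a high figure, because by difference red after 6.00 d still had 69.0% of its substrate, more than grey's 43.0% after 12.0 d.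

Autumn, dusk and winter have the same loading and 20 d, on average in winter's case. A dosed reagent begins at nothing and a tank holds its outlet mixture throughout, so I place them under noon.

The forecast gave noon 85%, autumn 63%, dusk 78% and winter 72%: “Noon is best.”

The flask gives noon 80.2%, autumn 66.8%, dusk 69.6% and winter 66.3%, so noon is highest.

    catalyst intermediate B ⇌ catalyst intermediate C (K = 0.130, k = 0.380 min⁻¹)
    substrate + free catalyst ⇌ catalyst intermediate A (K = 1300 M⁻¹, k = 620 M⁻¹ min⁻¹)
    partner + catalyst intermediate A ⇌ catalyst intermediate B (K = 1900 M⁻¹, k = 19.0 M⁻¹ min⁻¹)
    catalyst intermediate C ⇌ free catalyst + product (K = 0.00660 M, k = 0.180 min⁻¹)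

Noon ends 15 points under the budget and 6.2 points under my corrected figure, on the side I marked. In autumn at 10.6 d, each by the forward rate of its own step alone, catalyst intermediate A has a half-life of 0.12 h and catalyst intermediate C 0.064 h, against 3.0 d for partner. At 20.0 d catalyst intermediate B, the resting state, holds 77.1% of the catalyst in autumn. For the neighbour of autumn on 0.12 mol% of free catalyst, the turnover frequency gives a budget of 57.1%; that flask gives 47.3%.

The earlier runs and the new flask stem from a simulated flask for substances that don't exist; scatter was added.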